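## Retrosynthetic overview

1. Target 22 ⇒ C8 alcohol 16 + acid 20 (esterification last). Acid 20 ⇐ tiglic aldehyde by organocatalytic epoxidation, oxidation and C3 acetolysis.
2. 16 ⇐ acyclic bromo enal 13. One CrCl2-mediated Barbier cyclisation forms C6–C7: the ten-membered carbocycle closes first, the γ-lactone closes directly afterwards in the same flask.
3. 13 ⇐ aldehyde 9 by Morita–Baylis–Hillman reaction with methyl acrylate (C7–C11), then allylic transposition to the bromide.
4. 9 ⇐ 2-formyl enoate 6 + PMB-oxyacetaldehyde 7 by a D-proline cross-aldol (C8–C9 bond, both stereocentres, from achiral partners).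
5. 6 ⇐ neryl acetate 1 + methyl acrylate by ozonolysis, Morita–Baylis–Hillman reaction, bromination and N-oxide oxidation.

## Notes and assumptions

- Locants in the explanations use germacrane numbering: C1–C10 are the ring carbons (C6 carries the lactone oxygen, C7 is the ring-fusion CH, C8 and C9 carry the acyloxy groups, C10 carries ester carbon C14), C11–C13 form the methylene-lactone unit, C15 is the methyl on C4.
- Assumption: the amine/phosphoric acid pair named in step 12 gives the (2S,3R)-epoxide; if the opposite sense is found, its pseudo-enantiomer (9-amino(9-deoxy)epiquinine with (R)-TRIP) is used.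
- Assumption: aldehyde 7 is bought as a catalogue compound.
- The C8 descriptor is R in 8 and 9 and S from 10 onwards. The spatial arrangement is the same; only the CIP priority of C7 changes.

## Route

Step 1
Reactants: 1 neryl acetate
Product: 2 (2Z)-3-methyl-6-oxohex-2-en-1-yl acetate
Conditions: O3 (1.0 equiv), pyridine (3 equiv), CH2Cl2, −78 °C
Reagents that add atoms: ozone [O-][O+]=O
Why: Ozone attacks the electron-rich isopropylidene alkene in preference to the alkene deactivated by the allylic acetate, and pyridine diverts the carbonyl oxide directly to the aldehyde (chemoselective pyridine-modified ozonolysis).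

Step 2
Reactants: 2 (2Z)-3-methyl-6-oxohex-2-en-1-yl acetate; 3 methyl acrylate
Product: 4 methyl (6Z)-8-acetoxy-3-hydroxy-6-methyl-2-methylideneoct-6-enoate (racemic)
Conditions: 3 (4 equiv), DABCO (0.5 equiv), MeOH (1 equiv), rt, 3 d
Reagents that add atoms: none
Why: Morita–Baylis–Hillman reaction of an unhindered aliphatic aldehyde with methyl acrylate; the carbinol centre is racemic and is erased in step 3.

Step 3
Reactants: 4 methyl (6Z)-8-acetoxy-3-hydroxy-6-methyl-2-methylideneoct-6-enoate
Product: 5 methyl (2Z,6Z)-8-acetoxy-2-(bromomethyl)-6-methylocta-2,6-dienoate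
Conditions: NBS, Me2S, CH2Cl2, 0 °C → rt
Reagents that add atoms: N-bromosuccinimide O=C1CCC(=O)N1Br
Why: The sulfonium reagent formed from NBS and Me2S activates the allylic alcohol and bromide enters at the methylene terminus (SN2′ allylic transposition), giving the favoured (Z)-bromide with the chain trans to the ester, which is the C1=C10 geometry of the target.

Step 4
Reactants: 5 methyl (2Z,6Z)-8-acetoxy-2-(bromomethyl)-6-methylocta-2,6-dienoate
Product: 6 methyl (2E,6Z)-8-acetoxy-2-formyl-6-methylocta-2,6-dienoate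
Conditions: NMO (3 equiv), NaHCO3, MeCN, rt
Reagents that add atoms: N-methylmorpholine N-oxide C[N+]1([O-])CCOCC1
Why: Kornblum-type oxidation, in which the N-oxide is O-alkylated by the primary allylic bromide and base-induced elimination gives the aldehyde with the alkene geometry kept (chain cis to CHO, the smaller group).

Step 5
Reactants: 6 methyl (2E,6Z)-8-acetoxy-2-formyl-6-methylocta-2,6-dienoate; 7 2-[(4-methoxybenzyl)oxy]acetaldehyde
Product: 9 methyl (2E,6Z)-8-acetoxy-2-[(1R,2R)-2-[(4-methoxybenzyl)oxy]-1-(2-methylpropanoyloxy)-3-oxopropyl]-6-methylocta-2,6-dienoate, via aldol adduct 8 (not isolated)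
Conditions: D-proline (20 mol %), DMF, 4 °C, 7 (3 equiv) added by syringe pump over 20 h; then (i-PrCO)2O, pyridine, DMAP (10 mol %), CH2Cl2, 0 °C
Reagents that add atoms: isobutyric anhydride CC(C)C(=O)OC(=O)C(C)C
Why: Proposed new method: a proline-catalysed enamine cross-aldol whose acceptor is a 2-formyl-2-alkenoate, a class not yet used in enamine aldol chemistry; the (E)-enamine of 7 formed with D-proline adds to the formyl group of 6 through the hydrogen-bonded chair transition state of the Houk–List model, which gives the anti adduct and sets C8 (R) and C9 (R) in 8 (the 8S,9R centres of the target); 1,2-addition should outrun conjugate addition because the formyl carbon is the most electrophilic site and the β-carbon is alkyl-substituted, 6 has no α-hydrogen and cannot act as donor, and slow addition of 7 limits its self-aldol; the closest known reaction type is the proline-catalysed cross-aldol of α-oxyaldehydes with non-enolisable aldehydes; the carbinol is acylated in the same flask (DMAP-catalysed esterification) so that the β-hydroxy aldehyde is never handled.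

Step 6
Reactants: 9 methyl (2E,6Z)-8-acetoxy-2-[(1R,2R)-2-[(4-methoxybenzyl)oxy]-1-(2-methylpropanoyloxy)-3-oxopropyl]-6-methylocta-2,6-dienoate; 3 methyl acrylate
Product: 10 dimethyl (4S,5R,6E)-6-[(4Z)-6-acetoxy-4-methylhex-4-en-1-ylidene]-3-hydroxy-4-[(4-methoxybenzyl)oxy]-2-methylidene-5-(2-methylpropanoyloxy)heptanedioate (both C3 epimers)
Conditions: 3 (10 equiv, neat), DABCO (0.5 equiv), 0 °C → rt
Reagents that add atoms: none
Why: Morita–Baylis–Hillman reaction of an activated α-alkoxy aldehyde, which is fast enough at low temperature to outpace epimerisation at C8 and β-elimination; the new C7 carbinol need not be controlled because C7 becomes sp2 in step 9.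

Step 7
Reactants: 10 dimethyl (4S,5R,6E)-6-[(4Z)-6-acetoxy-4-methylhex-4-en-1-ylidene]-3-hydroxy-4-[(4-methoxybenzyl)oxy]-2-methylidene-5-(2-methylpropanoyloxy)heptanedioate
Product: 11 dimethyl (4S,5R,6E)-3-hydroxy-6-[(4Z)-6-hydroxy-4-methylhex-4-en-1-ylidene]-4-[(4-methoxybenzyl)oxy]-2-methylidene-5-(2-methylpropanoyloxy)heptanedioate
Conditions: immobilised Candida antarctica lipase B, MeOH (5 equiv), t-BuOMe, 30 °C
Reagents that add atoms: none
Why: Lipase-catalysed transesterification removes the unhindered primary allylic acetate under neutral conditions and leaves the hindered secondary isobutyrate and the conjugated methyl esters alone, with no base to cause acyl migration.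

Step 8
Reactants: 11 dimethyl (4S,5R,6E)-3-hydroxy-6-[(4Z)-6-hydroxy-4-methylhex-4-en-1-ylidene]-4-[(4-methoxybenzyl)oxy]-2-methylidene-5-(2-methylpropanoyloxy)heptanedioate
Product: 12 dimethyl (4S,5R,6E)-3-hydroxy-4-[(4-methoxybenzyl)oxy]-6-[(4Z)-4-methyl-6-oxohex-4-en-1-ylidene]-2-methylidene-5-(2-methylpropanoyloxy)heptanedioate
Conditions: MnO2 (15 equiv), CH2Cl2, rt
Reagents that add atoms: none
Why: MnO2 oxidises the primary allylic alcohol to the (Z)-enal without isomerisation (as for nerol to neral), while the secondary carbinol next to the acrylate reacts far more slowly.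

Step 9
Reactants: 12 dimethyl (4S,5R,6E)-3-hydroxy-4-[(4-methoxybenzyl)oxy]-6-[(4Z)-4-methyl-6-oxohex-4-en-1-ylidene]-2-methylidene-5-(2-methylpropanoyloxy)heptanedioate
Product: 13 methyl (2Z,4S,5R,6E,10Z)-2-(bromomethyl)-6-(methoxycarbonyl)-4-[(4-methoxybenzyl)oxy]-10-methyl-5-(2-methylpropanoyloxy)-12-oxododeca-2,6,10-trienoate
Conditions: NBS, Me2S, CH2Cl2, −20 → 0 °C
Reagents that add atoms: N-bromosuccinimide O=C1CCC(=O)N1Br
Why: The same SN2′ bromination as in step 3 converts the Morita–Baylis–Hillman alcohol into the (Z)-2-(bromomethyl)enoate under neutral conditions that the enal, the PMB ether and the esters tolerate.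

Step 10
Reactants: 13 methyl (2Z,4S,5R,6E,10Z)-2-(bromomethyl)-6-(methoxycarbonyl)-4-[(4-methoxybenzyl)oxy]-10-methyl-5-(2-methylpropanoyloxy)-12-oxododeca-2,6,10-trienoate
Product: 15 methyl (3aS,4S,5R,6E,10Z,11aR)-4-[(4-methoxybenzyl)oxy]-10-methyl-3-methylidene-5-(2-methylpropanoyloxy)-2-oxo-2,3,3a,4,5,8,9,11a-octahydrocyclodeca[b]furan-6-carboxylate, via hydroxy ester 14 (not isolated)
Conditions: CrCl2 (8 equiv), THF, rt, 13 added over 10 h (final 2 mM); then PPTS (cat.), CH2Cl2, rt
Reagents that add atoms: none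
Why: Intramolecular Nozaki–Hiyama (Barbier-type) allylation, in which CrCl2 (divalent chromium) turns the allylic bromide into an allylchromium species that adds through C7 to the enal carbonyl C6 in a chair-like six-membered transition state and closes the ten-membered ring; with C8–H eclipsing the alkene (allylic 1,3-strain) the aldehyde adds anti to the C8–C9 bond, which sets C7 (S), and the 6,7-anti adduct sets C6 (R), whose alkoxide closes the trans-fused lactone with loss of methanol; this mode of ring closure is established for germacranolides.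

Step 11
Reactants: 15 methyl (3aS,4S,5R,6E,10Z,11aR)-4-[(4-methoxybenzyl)oxy]-10-methyl-3-methylidene-5-(2-methylpropanoyloxy)-2-oxo-2,3,3a,4,5,8,9,11a-octahydrocyclodeca[b]furan-6-carboxylate
Product: 16 methyl (3aR,4S,5R,6E,10Z,11aR)-4-hydroxy-10-methyl-3-methylidene-5-(2-methylpropanoyloxy)-2-oxo-2,3,3a,4,5,8,9,11a-octahydrocyclodeca[b]furan-6-carboxylate
Conditions: DDQ (1.5 equiv), CH2Cl2/pH 7 buffer (10:1), 0 °C → rt
Reagents that add atoms: none
Why: Oxidative cleavage of the PMB ether by DDQ is neutral, so the neighbouring isobutyrate does not migrate and the methylene lactone and alkenes are untouched.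

Step 12
Reactants: 17 (2E)-2-methylbut-2-enal (tiglic aldehyde)
Product: 19 (2S,3R)-2,3-dimethyloxirane-2-carboxylic acid, via epoxy aldehyde 18 (not isolated)
Conditions: 9-amino(9-deoxy)epiquinidine (10 mol %), (S)-TRIP (10 mol %), 50% aq. H2O2, THF, 50 °C; then NaClO2, NaH2PO4, t-BuOH/H2O, 0 °C
Reagents that add atoms: hydrogen peroxide OO; sodium chlorite [Na+].[O-]Cl=O
Why: Iminium-catalysed nucleophilic (Weitz–Scheffer-type) epoxidation of an α-branched enal by the chiral primary amine/phosphoric acid pair sets C2 and C3 with the E geometry carried into the trans epoxide, and Pinnick oxidation (leftover H2O2 scavenges HOCl) gives the acid without handling the volatile epoxy aldehyde.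

Step 13
Reactants: 19 (2S,3R)-2,3-dimethyloxirane-2-carboxylic acid
Product: 20 (2S,3S)-3-acetoxy-2-hydroxy-2-methylbutanoic acid
Conditions: Ti(Oi-Pr)4 (1.5 equiv), AcOH (5 equiv), CH2Cl2, rt; aq. tartaric acid work-up
Reagents that add atoms: acetic acid CC(=O)O
Why: Titanium-mediated opening of a 2,3-epoxy acid, in which the carboxylate binds titanium and acetate is delivered to C3 with inversion (3R to 3S) while C2 keeps its oxygen and configuration.

Step 14
Reactants: 16 methyl (3aR,4S,5R,6E,10Z,11aR)-4-hydroxy-10-methyl-3-methylidene-5-(2-methylpropanoyloxy)-2-oxo-2,3,3a,4,5,8,9,11a-octahydrocyclodeca[b]furan-6-carboxylate; 20 (2S,3S)-3-acetoxy-2-hydroxy-2-methylbutanoic acid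
Product: 22 CNP0479879.1 (target), via mixed anhydride 21 (not isolated)
Conditions: 20 (3 equiv), 2,4,6-trichlorobenzoyl chloride, Et3N, THF, 0 °C → rt; then 16, DMAP, toluene, rt
Reagents that add atoms: none
Why: Yamaguchi esterification, in which DMAP attacks the aliphatic carbonyl of the mixed anhydride and the acylpyridinium acylates the hindered C8 alcohol; the tertiary hydroxyl of 20 is too hindered to compete and no stereocentre is touched.

## Compound list

1 | neryl acetate, (2Z)-3,7-dimethylocta-2,6-dien-1-yl acetate | CC(C)=CCC/C(C)=C\COC(C)=O | starting material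
2 | (2Z)-3-methyl-6-oxohex-2-en-1-yl acetate | O=CCC/C(C)=C\COC(C)=O | intermediate
3 | methyl acrylate | C=CC(=O)OC | starting material
4 | methyl (6Z)-8-acetoxy-3-hydroxy-6-methyl-2-methylideneoct-6-enoate (racemic) | C=C(C(=O)OC)C(O)CC/C(C)=C\COC(C)=O | intermediate
5 | methyl (2Z,6Z)-8-acetoxy-2-(bromomethyl)-6-methylocta-2,6-dienoate | BrC/C(C(=O)OC)=C\CC/C(C)=C\COC(C)=O | intermediate
6 | methyl (2E,6Z)-8-acetoxy-2-formyl-6-methylocta-2,6-dienoate | O=C/C(C(=O)OC)=C\CC/C(C)=C\COC(C)=O | intermediate
7 | 2-[(4-methoxybenzyl)oxy]acetaldehyde | O=CCOCc1ccc(OC)cc1 | starting material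
8 | aldol adduct, methyl (2E,6Z)-8-acetoxy-2-[(1R,2R)-1-hydroxy-2-[(4-methoxybenzyl)oxy]-3-oxopropyl]-6-methylocta-2,6-dienoate | O=C[C@H](OCc1ccc(OC)cc1)[C@H](O)/C(C(=O)OC)=C\CC/C(C)=C\COC(C)=O | intermediate
9 | methyl (2E,6Z)-8-acetoxy-2-[(1R,2R)-2-[(4-methoxybenzyl)oxy]-1-(2-methylpropanoyloxy)-3-oxopropyl]-6-methylocta-2,6-dienoate | O=C[C@H](OCc1ccc(OC)cc1)[C@H](OC(=O)C(C)C)/C(C(=O)OC)=C\CC/C(C)=C\COC(C)=O | intermediate
10 | dimethyl (4S,5R,6E)-6-[(4Z)-6-acetoxy-4-methylhex-4-en-1-ylidene]-3-hydroxy-4-[(4-methoxybenzyl)oxy]-2-methylidene-5-(2-methylpropanoyloxy)heptanedioate (both C3 epimers) | C=C(C(=O)OC)C(O)[C@H](OCc1ccc(OC)cc1)[C@H](OC(=O)C(C)C)/C(C(=O)OC)=C\CC/C(C)=C\COC(C)=O | intermediate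
11 | dimethyl (4S,5R,6E)-3-hydroxy-6-[(4Z)-6-hydroxy-4-methylhex-4-en-1-ylidene]-4-[(4-methoxybenzyl)oxy]-2-methylidene-5-(2-methylpropanoyloxy)heptanedioate (both C3 epimers) | C=C(C(=O)OC)C(O)[C@H](OCc1ccc(OC)cc1)[C@H](OC(=O)C(C)C)/C(C(=O)OC)=C\CC/C(C)=C\CO | intermediate
12 | dimethyl (4S,5R,6E)-3-hydroxy-4-[(4-methoxybenzyl)oxy]-6-[(4Z)-4-methyl-6-oxohex-4-en-1-ylidene]-2-methylidene-5-(2-methylpropanoyloxy)heptanedioate (both C3 epimers) | C=C(C(=O)OC)C(O)[C@H](OCc1ccc(OC)cc1)[C@H](OC(=O)C(C)C)/C(C(=O)OC)=C\CC/C(C)=C\C=O | intermediate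
13 | methyl (2Z,4S,5R,6E,10Z)-2-(bromomethyl)-6-(methoxycarbonyl)-4-[(4-methoxybenzyl)oxy]-10-methyl-5-(2-methylpropanoyloxy)-12-oxododeca-2,6,10-trienoate | BrC/C(C(=O)OC)=C\[C@H](OCc1ccc(OC)cc1)[C@H](OC(=O)C(C)C)/C(C(=O)OC)=C\CC/C(C)=C\C=O | intermediate
14 | hydroxy ester, methyl 2-[(1S,2R,3Z,7E,9R,10S)-2-hydroxy-8-(methoxycarbonyl)-10-[(4-methoxybenzyl)oxy]-4-methyl-9-(2-methylpropanoyloxy)cyclodeca-3,7-dien-1-yl]prop-2-enoate | C=C(C(=O)OC)[C@H]1[C@H](O)/C=C(/C)CC/C=C(/C(=O)OC)[C@@H](OC(=O)C(C)C)[C@H]1OCc1ccc(OC)cc1 | intermediate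
15 | methyl (3aS,4S,5R,6E,10Z,11aR)-4-[(4-methoxybenzyl)oxy]-10-methyl-3-methylidene-5-(2-methylpropanoyloxy)-2-oxo-2,3,3a,4,5,8,9,11a-octahydrocyclodeca[b]furan-6-carboxylate | C=C1C(=O)O[C@@H]2/C=C(/C)CC/C=C(/C(=O)OC)[C@@H](OC(=O)C(C)C)[C@@H](OCc3ccc(OC)cc3)[C@@H]12 | intermediate
16 | methyl (3aR,4S,5R,6E,10Z,11aR)-4-hydroxy-10-methyl-3-methylidene-5-(2-methylpropanoyloxy)-2-oxo-2,3,3a,4,5,8,9,11a-octahydrocyclodeca[b]furan-6-carboxylate | C=C1C(=O)O[C@@H]2/C=C(/C)CC/C=C(/C(=O)OC)[C@@H](OC(=O)C(C)C)[C@@H](O)[C@@H]12 | intermediate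
17 | (2E)-2-methylbut-2-enal (tiglic aldehyde) | C/C=C(\C)C=O | starting material
18 | epoxy aldehyde, (2S,3R)-2,3-dimethyloxirane-2-carbaldehyde | C[C@H]1O[C@]1(C)C=O | intermediate
19 | (2S,3R)-2,3-dimethyloxirane-2-carboxylic acid | C[C@H]1O[C@]1(C)C(=O)O | intermediate
20 | (2S,3S)-3-acetoxy-2-hydroxy-2-methylbutanoic acid | O=C(O)[C@@](C)(O)[C@H](C)OC(C)=O | intermediate
21 | mixed anhydride, (2S,3S)-3-acetoxy-2-hydroxy-2-methylbutanoic 2,4,6-trichlorobenzoic anhydride | O=C(OC(=O)c1c(Cl)cc(Cl)cc1Cl)[C@@](C)(O)[C@H](C)OC(C)=O | intermediate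
22 | CNP0479879.1, methyl (3aS,4S,5R,6E,10Z,11aR)-4-{[(2S,3S)-3-acetoxy-2-hydroxy-2-methylbutanoyl]oxy}-10-methyl-3-methylidene-5-(2-methylpropanoyloxy)-2-oxo-2,3,3a,4,5,8,9,11a-octahydrocyclodeca[b]furan-6-carboxylate | C=C1C(=O)O[C@@H]2/C=C(/C)CC/C=C(/C(=O)OC)[C@@H](OC(=O)C(C)C)[C@@H](OC(=O)[C@@](C)(O)[C@H](C)OC(C)=O)[C@@H]12 | target

## Step count and risk

Total step count: 14 (steps 1–11 and 14 in the main line, steps 12–13 for the side-chain acid).
Longest linear sequence: 12 steps, from neryl acetate 1 to target 22.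

The three steps most likely to fail:

**Step 5 (the proposed new aldol).** The enamine may add in conjugate fashion to 6, proline may enolise 6 at the γ-position, or 7 may mainly self-condense. The fallback uses known chemistry and sets out from 6. A chiral-diamine/Sn(OTf)2-promoted asymmetric Mukaiyama aldol (Bu2Sn(OAc)2, EtCN, −78 °C) with (Z)-1-(ethylsulfanyl)-2-[(4-methoxybenzyl)oxy]-1-(trimethylsilyloxy)ethene adds 1,2 to enals and is anti-selective for benzyl-type glycolate ethers. With the diamine enantiomer that gives the (2R,3R) series it provides the S-ethyl thioester aldol adduct F1. Acylation with isobutyric anhydride, pyridine and DMAP gives the isobutyrate thioester F2. Fukuyama reduction (Et3SiH, Pd on carbon, acetone) converts the thioester into the aldehyde, and the route is rejoined at 9.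

**Step 10 (macrocyclisation).** The reductive ring closure may give oligomers, the cis-fused lactone or the C7 epimer. The fallback sets out from 13 and separates formation of the allyl nucleophile from ring closure. Stannylation with (Bu3Sn)2 and catalytic Pd(PPh3)4 in THF gives the isolable allylstannane F3. BF3·OEt2 in dilute CH2Cl2 at −78 °C then triggers a Lewis-acid-promoted intramolecular allylstannane–aldehyde addition through an open transition state, with no reductive dimerisation possible. This gives hydroxy ester 14, and PPTS closes the lactone, so the route is rejoined at 15.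

**Step 6 (Morita–Baylis–Hillman reaction on aldehyde 9).** The amine may cause β-elimination of the isobutyrate or epimerise C8 before carbon–carbon bond formation. The fallback sets out from 9 and avoids amine catalysis. [1-(Methoxycarbonyl)ethenyl]diisobutylalane is pre-formed from methyl propiolate and i-Bu2AlH with NMO in THF at 0 °C and adds to 9 within minutes under non-basic conditions. It gives the same carbinol, so the route is rejoined at 10. This fallback makes no compound outside the list (F0).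

## Further compounds

F1 | step 5 | S-ethyl thioester aldol adduct, methyl (2E,6Z)-8-acetoxy-2-[(1R,2R)-3-(ethylsulfanyl)-1-hydroxy-2-[(4-methoxybenzyl)oxy]-3-oxopropyl]-6-methylocta-2,6-dienoate | CCSC(=O)[C@H](OCc1ccc(OC)cc1)[C@H](O)/C(C(=O)OC)=C\CC/C(C)=C\COC(C)=O
F2 | step 5 | isobutyrate thioester, methyl (2E,6Z)-8-acetoxy-2-[(1R,2R)-3-(ethylsulfanyl)-2-[(4-methoxybenzyl)oxy]-1-(2-methylpropanoyloxy)-3-oxopropyl]-6-methylocta-2,6-dienoate | CCSC(=O)[C@H](OCc1ccc(OC)cc1)[C@H](OC(=O)C(C)C)/C(C(=O)OC)=C\CC/C(C)=C\COC(C)=O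
F0 | step 6 | none | none
F3 | step 10 | allylstannane, methyl (2Z,4S,5R,6E,10Z)-6-(methoxycarbonyl)-4-[(4-methoxybenzyl)oxy]-10-methyl-5-(2-methylpropanoyloxy)-12-oxo-2-[(tributylstannyl)methyl]dodeca-2,6,10-trienoate | CCCC[Sn](CCCC)(CCCC)C/C(C(=O)OC)=C\[C@H](OCc1ccc(OC)cc1)[C@H](OC(=O)C(C)C)/C(C(=O)OC)=C\CC/C(C)=C\C=O
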